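**Retrosynthetic overview**

- The target is the diester of (2E,6E)-2,6-dimethylocta-2,6-dienedioic acid with two identical (4R,4aS,6R,7S,7aR) amino alcohols. Both acyl C–O bonds are cut (last step, carbodiimide); the diacid comes from geranyl acetate by allylic oxidation at C8 and oxidation of both termini.
- Each alcohol comes from the C6 ketone (hydride anti to the C7 methyl), the ketone from a beta-keto ester, and that from a C5–C6 Dieckmann closure of ring A (C4a, C5, C6, C7, C7a) across an all-cis piperidine with an acetate arm on C4a and a propanoate arm on C7a.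
- Feature used: on ring B (N2, C1, C3, C4, C4a, C7a) the hydrogens H4, H4a and H7a are all cis. This is the pattern left when hydrogen adds to one face of a 3,4,5-trisubstituted pyridine, so ring B is bought as an aromatic pyridine and ring A is only a cyclopentanone bridging the two cis arms.
- Ring order: pyridine ring B, then the two arms, then N-methylation and all-cis hydrogenation, then ring A by Dieckmann closure. C7 is set by equilibration beside the ketone and C6 by hydride. The racemate is resolved at the 6-alcohol, because the piperidine diester is an epimer mixture at the propanoate carbon and cannot be resolved cleanly.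

Key step: step 5

Remark on the chemistry: which enantiomer of the racemic 6-alcohol gives the less soluble salt with a given diacyl tartaric acid cannot be predicted. Both enantiomers of the acid are commercial; the one that crystallises with the (6R) alcohol is used in step 8. Racemic compounds are drawn as the enantiomer that leads to the target.

**Route**

Step 1
Reactants: 1 3-bromo-4,5-dimethylpyridine; 2 dimethyl carbonate
Product: 3 methyl 2-(3-bromo-5-methylpyridin-4-yl)acetate
Conditions: LiN(i-Pr)2 (2.2 equiv), THF, −78 °C; then 2 (1.2 equiv), −78 → 0 °C; aq. NH4Cl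
Reagents that add atoms: none
Why: Lateral lithiation and Claisen-type C-acylation: the 4-methyl group is the only position whose carbanion is delocalised onto the ring nitrogen, so the amide base removes its proton in preference to the 5-methyl and ring C–H positions at −78 °C, and the second equivalent of base stores the more acidic arylacetate product as its enolate, which stops double acylation; no stereocentre is formed.

Step 2
Reactants: 3 methyl 2-(3-bromo-5-methylpyridin-4-yl)acetate; 4 methyl 2-bromopropanoate (racemic)
Product: 6 methyl 2-[4-(2-methoxy-2-oxoethyl)-5-methylpyridin-3-yl]propanoate (racemic), via bromozinc ester enolate 5 (not isolated)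
Conditions: 4 (1.6 equiv), Zn dust, TMSCl (cat.), THF, rt; then 3, Pd(dba)2 (2 mol%), P(t-Bu)3 (2 mol%), THF, rt → 50 °C
Reagents that add atoms: none
Why: Negishi-type alpha-arylation of a Reformatsky reagent: zerovalent palladium inserts into the C3–Br bond, the zinc enolate transmetalates and the C-bound palladium enolate reductively eliminates, and because a zinc enolate is a weak base the acidic CH2 of the pyridylacetate and both methyl esters should survive; the propanoate stereocentre forms as a racemate, which does not matter because it is equilibrated in steps 5 and 6.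

Step 3
Reactants: 6 methyl 2-[4-(2-methoxy-2-oxoethyl)-5-methylpyridin-3-yl]propanoate
Product: 7 3-(1-methoxy-1-oxopropan-2-yl)-4-(2-methoxy-2-oxoethyl)-1,5-dimethylpyridin-1-ium trifluoromethanesulfonate (racemic)
Conditions: MeOTf (1.05 equiv), CH2Cl2, 0 °C → rt
Reagents that add atoms: methyl trifluoromethanesulfonate, COS(=O)(=O)C(F)(F)F
Why: Menshutkin N-alkylation: the ring nitrogen, flanked by two C–H positions, is the only nucleophile for the methylating agent, which installs the N2 methyl group of the target, activates the ring for mild hydrogenation and, with a triflate counter-ion, avoids halide poisoning of platinum; no stereocentre is formed.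

Step 4
Reactants: 7 the pyridinium triflate
Product: 8 methyl 2-[(3R*,4S*,5R*)-4-(2-methoxy-2-oxoethyl)-1,5-dimethylpiperidin-3-yl]propanoate (racemic; both epimers at the propanoate carbon)
Conditions: H2 (4 atm), PtO2 (5 mol%), MeOH, rt; then aq. Na2CO3, CH2Cl2
Reagents that add atoms: none
Why: Heterogeneous hydrogenation of a pyridinium salt: the flat ring lies on the platinum surface by one face and takes all its hydrogen from that face, so the hydrogens on piperidine C3, C4 and C5 (later H7a, H4a and H4) should come out mutually cis, while the exocyclic propanoate centre is not controlled and the product is racemic; the tertiary N-methyl amine cannot lactamise onto the ester arms.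

Step 5
Reactants: 8 the all-cis piperidine diester
Product: 9 methyl (4R*,4aS*,7aR*)-6-hydroxy-2,4,7-trimethyl-2,3,4,4a,7,7a-hexahydro-1H-cyclopenta[c]pyridine-5-carboxylate (racemic; enol form; C7 as carried)
Conditions: KOtBu (1.5 equiv), THF, 0 °C → rt; then AcOH to pH 7–8
Reagents that add atoms: none
Why: Dieckmann condensation: tert-butoxide forms both ester enolates of 8 reversibly, the acetate-arm enolate carbon C5 adds to the propanoate carbonyl C6, the tetrahedral intermediate expels methoxide, and the new beta-keto ester is deprotonated at C5, which pulls the equilibrium over. The closest known reaction type is the alkoxide-mediated cyclisation of a 1,6-diester to a 2-oxocyclopentanecarboxylate. Ring A closes in a 5-(enolexo)-exo-trig mode and can only be cis-fused, because the two arms sit cis on C4a and C7a of the piperidine. The step needs regioselectivity between the two Claisen directions: attack of C7 on the acetate carbonyl would give a beta-keto ester with a quaternary C7 and no proton between the carbonyls, so that adduct reverts by retro-Claisen cleavage while the C5-ester product is drained as its potassium enolate. No lasting stereocentre is created, since C5 is trigonal in the enol; C7 epimerises through the propanoate enolate before closure and is fixed in step 6, and C4, C4a and C7a carry no acidic hydrogen and stay as the hydrogenation left them.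

Step 6
Reactants: 9 the enolised beta-keto ester
Product: 11 (4R*,4aS*,7S*,7aR*)-2,4,7-trimethyloctahydro-6H-cyclopenta[c]pyridin-6-one (racemic), via beta-keto acid 10 (not isolated)
Conditions: 6 M HCl, reflux; NaOH to pH 12, CH2Cl2; then NaOMe (0.1 equiv), MeOH, rt
Reagents that add atoms: none
Why: Acid hydrolysis of the beta-keto ester and decarboxylation of the beta-keto acid through its cyclic six-membered transition state, run on the protonated amine because chloride-mediated dealkoxycarbonylation in hot DMSO would release chloromethane beside a nucleophilic tertiary amine; C7 now lies alpha to the ketone and is equilibrated by enolisation to the epimer with the methyl group on the convex face, trans to C1, as expected for a 2,3-disubstituted cyclopentanone.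

Step 7
Reactants: 11 the racemic ketone
Product: 12 (4R*,4aS*,6R*,7S*,7aR*)-2,4,7-trimethyloctahydro-1H-cyclopenta[c]pyridin-6-ol (racemic)
Conditions: Li[HB(s-Bu)3] (1.2 equiv), THF, −78 °C; then H2O; acid–base extraction
Reagents that add atoms: none
Why: Diastereoselective ketone reduction with a bulky trialkylborohydride: hydride should reach C6 from the face opposite the adjacent C7 methyl group, as 2-alkylcyclopentanones give cis alcohols with this reagent, which sets C6 with oxygen cis to the C7 methyl group and on the face of H4a and H7a; the non-oxidative work-up avoids N-oxide formation.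

Step 8
Reactants: 12 the racemic alcohol
Product: 13 (4R,4aS,6R,7S,7aR)-6-hydroxy-2,4,7-trimethyloctahydro-1H-cyclopenta[c]pyridin-2-ium hydrogen 2,3-bis[(4-methylbenzoyl)oxy]butanedioate (1:1 salt)
Conditions: the appropriate enantiomer of di-p-toluoyltartaric acid (1.0 equiv), EtOH, reflux → rt; recrystallise to constant rotation
Reagents that add atoms: 2,3-bis[(4-methylbenzoyl)oxy]butanedioic acid, OC(=O)C(OC(=O)c1ccc(C)cc1)C(OC(=O)c1ccc(C)cc1)C(=O)O
Why: Classical resolution through diastereomeric salts: the tertiary amine forms a 1:1 hydrogen tartrate, the two diastereomeric salts differ in solubility and the less soluble one is recrystallised, its configuration to be confirmed by X-ray diffraction against the known centres of the acid; no stereocentre is formed, one enantiomer is selected.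

Step 9
Reactants: 13 the diastereomerically pure salt
Product: 14 (4R,4aS,6R,7S,7aR)-2,4,7-trimethyloctahydro-1H-cyclopenta[c]pyridin-6-ol
Conditions: 2 M aq. K2CO3, CH2Cl2, rt
Reagents that add atoms: none
Why: Acid–base liberation of the free amine from its salt, which leaves all five stereocentres untouched and sends the resolving acid into the aqueous layer for recovery.

Step 10
Reactants: 15 geranyl acetate
Product: 16 (2E,6E)-8-hydroxy-3,7-dimethylocta-2,6-dien-1-yl acetate
Conditions: SeO2 (0.1 equiv), t-BuOOH (3 equiv), salicylic acid (0.1 equiv), CH2Cl2, rt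
Reagents that add atoms: tert-butyl hydroperoxide (terminal oxidant, source of the new oxygen by way of SeO2), CC(C)(C)OO
Why: Allylic oxidation by catalytic SeO2 (ene reaction followed by [2,3]-sigmatropic shift), which attacks the more electron-rich 6,7-alkene remote from the acetate and selects its E-methyl group, so the 6E geometry is kept; any over-oxidised 8-aldehyde converges with the main line at step 12.

Step 11
Reactants: 16 the 8-hydroxy acetate
Product: 17 (2E,6E)-2,6-dimethylocta-2,6-diene-1,8-diol
Conditions: K2CO3 (0.2 equiv), MeOH, rt
Reagents that add atoms: none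
Why: Base-catalysed methanolysis (transesterification) of the allylic acetate; neither alkene is touched.

Step 12
Reactants: 17 the diol
Product: 18 (2E,6E)-2,6-dimethylocta-2,6-dienedial
Conditions: TEMPO (0.1 equiv), PhI(OAc)2 (2.3 equiv), CH2Cl2, rt
Reagents that add atoms: none
Why: Nitroxyl-catalysed oxidation of both allylic alcohols with PhI(OAc)2 as the stoichiometric oxidant, which stops at the aldehyde in the absence of water and is mild enough to keep both trisubstituted E-enals from isomerising.

Step 13
Reactants: 18 the dialdehyde
Product: 19 (2E,6E)-2,6-dimethylocta-2,6-dienedioic acid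
Conditions: NaClO2 (4 equiv), NaH2PO4, 2-methylbut-2-ene (excess), t-BuOH/H2O, rt; acidify to pH 3
Reagents that add atoms: sodium chlorite, [Na+].[O-]Cl=O
Why: Pinnick oxidation: chlorous acid converts each conjugated aldehyde into the acid without touching the alkenes, while 2-methylbut-2-ene traps the hypochlorous acid formed.

Step 14
Reactants: 14 the resolved alcohol (2.2 equiv); 19 the diacid
Product: 20 bis[(4R,4aS,6R,7S,7aR)-2,4,7-trimethyloctahydro-1H-cyclopenta[c]pyridin-6-yl] (2E,6E)-2,6-dimethylocta-2,6-dienedioate (CNP0240822.3)
Conditions: DCC (2.4 equiv), DMAP (0.3 equiv), CH2Cl2, 0 °C → rt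
Reagents that add atoms: none
Why: Steglich esterification: the carbodiimide activates each carboxyl group as an O-acylisourea, DMAP relays the acyl group to the C6 hydroxyl, and since the C6–O bond is never broken the (6R) configuration is retained at both ends; the tertiary amines do not interfere.

**Compound list**

1 | 3-bromo-4,5-dimethylpyridine | Cc1cncc(Br)c1C | starting material
2 | dimethyl carbonate | COC(=O)OC | starting material
3 | methyl 2-(3-bromo-5-methylpyridin-4-yl)acetate | COC(=O)Cc1c(C)cncc1Br | intermediate
4 | methyl 2-bromopropanoate (racemic) | COC(=O)C(C)Br | starting material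
5 | bromo(1-methoxy-1-oxopropan-2-yl)zinc (Reformatsky reagent, not isolated) | COC(=O)C(C)[Zn]Br | intermediate
6 | methyl 2-[4-(2-methoxy-2-oxoethyl)-5-methylpyridin-3-yl]propanoate (racemic) | COC(=O)Cc1c(C)cncc1C(C)C(=O)OC | intermediate
7 | 3-(1-methoxy-1-oxopropan-2-yl)-4-(2-methoxy-2-oxoethyl)-1,5-dimethylpyridin-1-ium trifluoromethanesulfonate (racemic) | COC(=O)Cc1c(C)c[n+](C)cc1C(C)C(=O)OC.[O-]S(=O)(=O)C(F)(F)F | intermediate
8 | methyl 2-[(3R*,4S*,5R*)-4-(2-methoxy-2-oxoethyl)-1,5-dimethylpiperidin-3-yl]propanoate (racemic, all-cis ring, both epimers at the propanoate carbon) | COC(=O)C[C@@H]1[C@@H](CN(C)C[C@@H]1C)C(C)C(=O)OC | intermediate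
9 | methyl (4R*,4aS*,7aR*)-6-hydroxy-2,4,7-trimethyl-2,3,4,4a,7,7a-hexahydro-1H-cyclopenta[c]pyridine-5-carboxylate (racemic, enol form, C7 as carried) | OC1=C(C(=O)OC)[C@@H]2[C@@H](CN(C)C[C@@H]2C)C1C | intermediate
10 | (4R*,4aS*,7aR*)-2,4,7-trimethyl-6-oxooctahydro-1H-cyclopenta[c]pyridine-5-carboxylic acid (racemic, not isolated) | OC(=O)C1[C@@H]2[C@@H](CN(C)C[C@@H]2C)C(C)C1=O | intermediate
11 | (4R*,4aS*,7S*,7aR*)-2,4,7-trimethyloctahydro-6H-cyclopenta[c]pyridin-6-one (racemic) | O=C1C[C@@H]2[C@@H](CN(C)C[C@@H]2C)[C@@H]1C | intermediate
12 | (4R*,4aS*,6R*,7S*,7aR*)-2,4,7-trimethyloctahydro-1H-cyclopenta[c]pyridin-6-ol (racemic) | O[C@@H]1C[C@@H]2[C@@H](CN(C)C[C@@H]2C)[C@@H]1C | intermediate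
13 | (4R,4aS,6R,7S,7aR)-6-hydroxy-2,4,7-trimethyloctahydro-1H-cyclopenta[c]pyridin-2-ium hydrogen 2,3-bis[(4-methylbenzoyl)oxy]butanedioate (one enantiomer of the acid, its hand not drawn here or in step 8) | O[C@@H]1C[C@@H]2[C@@H](C[NH+](C)C[C@@H]2C)[C@@H]1C.OC(=O)C(OC(=O)c1ccc(C)cc1)C(OC(=O)c1ccc(C)cc1)C([O-])=O | intermediate
14 | (4R,4aS,6R,7S,7aR)-2,4,7-trimethyloctahydro-1H-cyclopenta[c]pyridin-6-ol | O[C@@H]1C[C@@H]2[C@@H](CN(C)C[C@@H]2C)[C@@H]1C | intermediate
15 | geranyl acetate | CC(C)=CCC/C(C)=C/COC(C)=O | starting material
16 | (2E,6E)-8-hydroxy-3,7-dimethylocta-2,6-dien-1-yl acetate | CC(=O)OC/C=C(\C)CC/C=C(\C)CO | intermediate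
17 | (2E,6E)-2,6-dimethylocta-2,6-diene-1,8-diol | OC/C=C(\C)CC/C=C(\C)CO | intermediate
18 | (2E,6E)-2,6-dimethylocta-2,6-dienedial | O=C/C=C(\C)CC/C=C(\C)C=O | intermediate
19 | (2E,6E)-2,6-dimethylocta-2,6-dienedioic acid | OC(=O)/C=C(\C)CC/C=C(\C)C(=O)O | intermediate
20 | bis[(4R,4aS,6R,7S,7aR)-2,4,7-trimethyloctahydro-1H-cyclopenta[c]pyridin-6-yl] (2E,6E)-2,6-dimethylocta-2,6-dienedioate | C/C(=C\C(=O)O[C@@H]1C[C@@H]2[C@@H](CN(C)C[C@@H]2C)[C@@H]1C)CC/C=C(\C)C(=O)O[C@@H]1C[C@@H]2[C@@H](CN(C)C[C@@H]2C)[C@@H]1C | target

**Step count**

Total: 14 steps. Longest linear sequence: 10 steps (steps 1–9 and 14); the diacid branch is steps 10–13.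

**Three steps most likely to fail**

Step 8 (resolution). The two diastereomeric salts may crystallise together or not at all, so that no enrichment is reached. The fallback is an enzymatic kinetic resolution that sets out from 12. Acylation with vinyl acetate over immobilised Candida antarctica lipase B in MTBE should, by the empirical size rule for lipase acylation of secondary alcohols (CH(CH3) side large, CH2 side medium), esterify the (6R) enantiomer. This would give (4R,4aS,6R,7S,7aR)-2,4,7-trimethyloctahydro-1H-cyclopenta[c]pyridin-6-yl acetate F1, which is separated from the unreacted (6S) alcohol by chromatography. Methanolysis with K2CO3 in MeOH returns the route at 14.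

Step 7 (ketone reduction). Shielding of the concave face by ring B may steer the bulky hydride to the convex face, the face of H4a and H7a, and deliver the C6 epimer. The fallback sets out from 11 and takes that outcome on purpose. NaBH4 in MeOH at −20 °C, a small hydride expected to add from the convex face, should give racemic (4R*,4aS*,6S*,7S*,7aR*)-2,4,7-trimethyloctahydro-1H-cyclopenta[c]pyridin-6-ol F2. Mitsunobu inversion with 4-nitrobenzoic acid, PPh3 and DIAD in THF would give racemic (4R*,4aS*,6R*,7S*,7aR*)-2,4,7-trimethyloctahydro-1H-cyclopenta[c]pyridin-6-yl 4-nitrobenzoate F3. Methanolysis with K2CO3 in MeOH comes back to the route at 12.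

Step 4 (hydrogenation). Partly reduced tetrahydropyridinium intermediates may leave the surface, isomerise and re-adsorb by the other face, which would erode the all-cis delivery. The fallback sets out from 6 and reduces before N-methylation. The neutral pyridine is hydrogenated as its hydrochloride over rhodium on carbon (5 wt% Rh/C, H2 50 atm, MeOH/HCl), the metal that holds arenes most firmly face-on. The free base, methyl 2-[(3R*,4S*,5R*)-4-(2-methoxy-2-oxoethyl)-5-methylpiperidin-3-yl]propanoate F4, is liberated cold and N-methylated at once by reductive amination (aq. CH2O, NaBH(OAc)3, 1,2-dichloroethane). This returns to the route at 8.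

**Further compounds**

F1 | step 8 | (4R,4aS,6R,7S,7aR)-2,4,7-trimethyloctahydro-1H-cyclopenta[c]pyridin-6-yl acetate | CC(=O)O[C@@H]1C[C@@H]2[C@@H](CN(C)C[C@@H]2C)[C@@H]1C
F2 | step 7 | (4R*,4aS*,6S*,7S*,7aR*)-2,4,7-trimethyloctahydro-1H-cyclopenta[c]pyridin-6-ol (racemic) | O[C@H]1C[C@@H]2[C@@H](CN(C)C[C@@H]2C)[C@@H]1C
F3 | step 7 | (4R*,4aS*,6R*,7S*,7aR*)-2,4,7-trimethyloctahydro-1H-cyclopenta[c]pyridin-6-yl 4-nitrobenzoate (racemic) | O=C(O[C@@H]1C[C@@H]2[C@@H](CN(C)C[C@@H]2C)[C@@H]1C)c1ccc(cc1)[N+](=O)[O-]
F4 | step 4 | methyl 2-[(3R*,4S*,5R*)-4-(2-methoxy-2-oxoethyl)-5-methylpiperidin-3-yl]propanoate (racemic, both epimers at the propanoate carbon) | COC(=O)C[C@@H]1[C@@H](CNC[C@@H]1C)C(C)C(=O)OC
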